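## Retrosynthetic overview

1. C3–C4: the 14-membered carbocycle is closed last, by a nickel-catalysed reductive coupling of the C3 aldehyde with a methyl-capped alkyne (sets 3S and 4E).
2. C8–C9: a Negishi coupling joins the east lactone (alkylzinc at C9) to the west Z-iodo enyne C4–C8, made from but-2-yn-1-ol and a propynyl Grignard reagent.
3. O–C12: the ε-lactone comes from acid-catalysed opening of an (11R,12R)-epoxide by the C16 carboxylic acid with inversion at C12; the epoxide comes from Shi epoxidation of the 11E alkene.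
4. C1–C14: a copper-catalysed asymmetric SN2′ alkylation of a Baylis–Hillman-type bromide (C1–C3, C15–C17) with a dialkylzinc (C9–C14) sets C1 and the α-methylene ester.
5. Ring order: seven-membered lactone first (step 16), 14-membered carbocycle last (step 20).

Assumption: atoms are labelled by cembrane numbering (ring carbons C1–C14, C1 bearing the acrylate; C15 acrylate α-carbon, C16 lactone carbonyl, C17 exocyclic CH2), and commercial solutions of prop-1-yn-1-ylmagnesium bromide and oxirane count as starting materials.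

## Route

**West fragment (C4–C8)**

Step 1
Reactants: 1 but-2-yn-1-ol
Product: 3 (Z)-3-iodobut-2-en-1-ol, via cyclic sodium alkenylalanate 2 (not isolated)
Conditions: NaAlH2(OCH2CH2OMe)2, THF, 0 °C → rt; then I2, −78 °C → 0 °C
Reagents that add atoms: iodine, [I][I]
Why: Alkoxide-directed trans-hydroalumination of the propargylic alcohol places aluminium on C3 inside a five-membered alanate, and iodinolysis with retention gives the Z vinyl iodide that fixes the later C7=C8 geometry (hydroalumination–iodination).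

Step 2
Reactants: 3 (Z)-3-iodobut-2-en-1-ol
Product: 4 (Z)-1-bromo-3-iodobut-2-ene
Conditions: CBr4, PPh3, CH2Cl2, 0 °C
Reagents that add atoms: carbon tetrabromide, BrC(Br)(Br)Br
Why: Appel bromination converts the primary allylic alcohol by SN2 displacement at CH2 and leaves the vinyl iodide and the Z geometry untouched.

Step 3
Reactants: 4 (Z)-1-bromo-3-iodobut-2-ene; 5 prop-1-yn-1-ylmagnesium bromide (CH3C≡CMgBr, 0.5 M in THF)
Product: 6 (Z)-2-iodohept-2-en-5-yne
Conditions: CuBr·SMe2 (5 mol%), THF, −20 °C → rt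
Reagents that add atoms: none
Why: Copper-catalysed alkynyl Grignard–allyl bromide coupling occurs at the primary carbon (the other allylic terminus is fully substituted) and needs no palladium, so the vinyl iodide survives and the skipped enyne C4–C8 results.

**East nucleophile (C9–C14)**

Step 4
Reactants: 7 but-3-yn-1-ol
Product: 8 (but-3-yn-1-yloxy)(tert-butyl)dimethylsilane
Conditions: TBSCl, imidazole, CH2Cl2, rt
Reagents that add atoms: tert-butyldimethylsilyl chloride, CC(C)(C)[Si](C)(C)Cl
Why: Standard silyl ether formation masks the hydroxyl group so that it does not consume the organoaluminium and organolithium reagents of the next step.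

Step 5
Reactants: 8 (but-3-yn-1-yloxy)(tert-butyl)dimethylsilane; 9 oxirane
Product: 12 (E)-6-{[tert-butyl(dimethyl)silyl]oxy}-4-methylhex-3-en-1-ol, via alkenyldimethylalane 10 (not isolated), via lithium alkenylalanate 11 (not isolated)
Conditions: Me3Al, Cp2ZrCl2 (25 mol%), CH2Cl2, 0 °C → rt; evaporate; n-BuLi, THF–hexane, −78 → 0 °C; then 9, −30 °C → rt
Reagents that add atoms: trimethylaluminium, C[Al](C)C
Why: Negishi zirconium-catalysed syn-carboalumination adds methyl (to the internal carbon) and aluminium across the alkyne, which sets the E C11=C12 geometry, and the derived lithium alanate opens oxirane to add C10–C9 with retention of that geometry.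

Step 6
Reactants: 12 (E)-6-{[tert-butyl(dimethyl)silyl]oxy}-4-methylhex-3-en-1-ol
Product: 13 tert-butyl{[(E)-6-chloro-3-methylhex-3-en-1-yl]oxy}dimethylsilane
Conditions: PPh3, NCS, CH2Cl2, 0 °C → rt
Reagents that add atoms: N-chlorosuccinimide, O=C1CCC(=O)N1Cl
Why: Appel-type chlorination of the primary alcohol is an SN2 process and installs a chloride that is inert until the Finkelstein exchange.

Step 7
Reactants: 13 tert-butyl{[(E)-6-chloro-3-methylhex-3-en-1-yl]oxy}dimethylsilane
Product: 14 (E)-6-chloro-3-methylhex-3-en-1-ol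
Conditions: CSA (10 mol%), MeOH, rt
Reagents that add atoms: none
Why: Acid-catalysed methanolysis removes the primary silyl ether without touching the alkyl chloride or the trisubstituted alkene.

Step 8
Reactants: 14 (E)-6-chloro-3-methylhex-3-en-1-ol
Product: 15 (E)-6-chloro-1-iodo-3-methylhex-3-ene
Conditions: I2, PPh3, imidazole, CH2Cl2, 0 °C
Reagents that add atoms: iodine, [I][I]
Why: Appel iodination of the primary alcohol gives the iodide needed for iodine–zinc exchange while the chloride stays in place.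

**East electrophile (C1–C3, C15–C17)**

Step 9
Reactants: 16 3,3-dimethoxyprop-1-ene
Product: 18 3,3-dimethoxypropan-1-ol, via B-alkyl-9-BBN adduct 17 (not isolated)
Conditions: 9-BBN, THF, 0 °C → rt; then NaOH, H2O2, 0 °C
Reagents that add atoms: hydrogen peroxide, OO
Why: Hydroboration–oxidation with bulky 9-BBN places boron on the terminal carbon (anti-Markovnikov), and basic peroxide oxidation leaves the acetal intact.

Step 10
Reactants: 18 3,3-dimethoxypropan-1-ol
Product: 19 3,3-dimethoxypropanal
Conditions: Dess–Martin periodinane, pyridine, CH2Cl2, 0 °C → rt (used at once)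
Reagents that add atoms: none
Why: Buffered Dess–Martin oxidation gives the aldehyde under neutral conditions, which avoids loss of methanol from the β-acetal.

Step 11
Reactants: 19 3,3-dimethoxypropanal; 20 methyl prop-2-ynoate
Product: 22 methyl 3-hydroxy-5,5-dimethoxy-2-methylidenepentanoate (racemic), via alkenylaluminium reagent 21 (not isolated)
Conditions: 20, i-Bu2AlH, NMO, THF, 0 °C; then 19, 0 °C → rt
Reagents that add atoms: none
Why: Conjugate hydroalumination of the propiolate gives an α-aluminoacrylate that adds to the aldehyde at 0 °C (vinylalumination, an organometallic route to the Morita–Baylis–Hillman adduct), fast enough that the base-sensitive aldehyde does not eliminate; the racemic carbinol centre is removed in step 12.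

Step 12
Reactants: 22 methyl 3-hydroxy-5,5-dimethoxy-2-methylidenepentanoate
Product: 23 methyl (Z)-2-(bromomethyl)-5,5-dimethoxypent-2-enoate
Conditions: NBS, Me2S, CH2Cl2, 0 °C → rt
Reagents that add atoms: N-bromosuccinimide, O=C1CCC(=O)N1Br
Why: Activation of the allylic alcohol as an alkoxysulfonium salt (Corey–Kim type) and SN2′ attack of bromide transposes the alkene to the thermodynamically favoured Z 2-(bromomethyl)enoate.

**Union, lactone, ring closure**

Step 13
Reactants: 15 (E)-6-chloro-1-iodo-3-methylhex-3-ene; 23 methyl (Z)-2-(bromomethyl)-5,5-dimethoxypent-2-enoate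
Product: 25 methyl (3S,6E)-9-chloro-3-(2,2-dimethoxyethyl)-6-methyl-2-methylidenenon-6-enoate, via dialkylzinc 24 (not isolated)
Conditions: 15 (2.4 equiv), Et2Zn, CuI (0.3 mol%), 50 °C, then vacuum; 23 (1 equiv), (CuOTf)2·C6H6 (2.5 mol%), phosphoramidite L1 [(S)-BINOL-derived N,N-bis((S)-1-phenylethyl)phosphoramidite, 6 mol%], THF, −40 °C
Reagents that add atoms: none
Why: Copper-catalysed asymmetric allylic alkylation (SN2′) of the Baylis–Hillman-type bromide with the dialkylzinc delivers the alkyl group to the enoate β-carbon with loss of bromide, which forms C1–C14, unveils the α-methylene ester and sets C1 (S) under control of the chiral phosphoramidite–copper catalyst (the ligand antipode that gives 3S is used).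

Step 14
Reactants: 25 methyl (3S,6E)-9-chloro-3-(2,2-dimethoxyethyl)-6-methyl-2-methylidenenon-6-enoate
Product: 26 methyl (3S)-5-[(2R,3R)-3-(2-chloroethyl)-2-methyloxiran-2-yl]-3-(2,2-dimethoxyethyl)-2-methylidenepentanoate
Conditions: D-fructose-derived Shi ketone (30 mol%), KHSO5 (Oxone), K2CO3, Bu4NHSO4, MeCN–CH2(OMe)2–aq. Na2B4O7 buffer (pH 10.5), 0 °C
Reagents that add atoms: potassium peroxymonosulfate, [K+].[O-]S(=O)(=O)OO
Why: Shi asymmetric epoxidation: the chiral dioxirane attacks only the electron-rich trisubstituted alkene (the acrylate is inert) through the spiro transition state that gives the (R,R)-epoxide from E-trisubstituted alkenes, which sets C11 (R).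

Step 15
Reactants: 26 methyl (3S)-5-[(2R,3R)-3-(2-chloroethyl)-2-methyloxiran-2-yl]-3-(2,2-dimethoxyethyl)-2-methylidenepentanoate
Product: 27 (3S)-5-[(2R,3R)-3-(2-chloroethyl)-2-methyloxiran-2-yl]-3-(2,2-dimethoxyethyl)-2-methylidenepentanoic acid
Conditions: LiOH, THF–H2O, 0 °C → rt; then cold 1 M HCl to pH 4
Reagents that add atoms: lithium hydroxide, [Li+].[OH-]
Why: Saponification of the methyl ester; the epoxide, the acetal and the primary chloride are stable to cold aqueous base and the acidification is kept mild.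

Step 16
Reactants: 27 (3S)-5-[(2R,3R)-3-(2-chloroethyl)-2-methyloxiran-2-yl]-3-(2,2-dimethoxyethyl)-2-methylidenepentanoic acid
Product: 29 (1R)-3-chloro-1-[(2S,5S)-5-(2,2-dimethoxyethyl)-2-methyl-6-methylidene-7-oxooxepan-2-yl]propyl acetate, via hydroxy lactone 28 (not isolated)
Conditions: CSA (10 mol%), 4 Å MS, CH2Cl2, 0 °C → rt; then Et3N, Ac2O, DMAP, rt
Reagents that add atoms: acetic anhydride, CC(=O)OC(C)=O
Why: Acid-catalysed intramolecular epoxide opening (7-exo) by the carboxylic acid at the tertiary carbon with inversion turns the (12R)-epoxide carbon into the (12S) lactone carbon and forms the ε-lactone ring, while C11 keeps its R configuration and its freed hydroxyl group is acetylated in the same flask.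

Step 17
Reactants: 29 (1R)-3-chloro-1-[(2S,5S)-5-(2,2-dimethoxyethyl)-2-methyl-6-methylidene-7-oxooxepan-2-yl]propyl acetate
Product: 30 (1R)-1-[(2S,5S)-5-(2,2-dimethoxyethyl)-2-methyl-6-methylidene-7-oxooxepan-2-yl]-3-iodopropyl acetate
Conditions: NaI, butan-2-one, 75 °C
Reagents that add atoms: sodium iodide, [Na+].[I-]
Why: Finkelstein exchange of the primary chloride for iodide, driven by precipitation of NaCl, gives the substrate for zinc insertion.

Step 18
Reactants: 30 (1R)-1-[(2S,5S)-5-(2,2-dimethoxyethyl)-2-methyl-6-methylidene-7-oxooxepan-2-yl]-3-iodopropyl acetate; 6 (Z)-2-iodohept-2-en-5-yne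
Product: 32 (1R,4Z)-1-[(2S,5S)-5-(2,2-dimethoxyethyl)-2-methyl-6-methylidene-7-oxooxepan-2-yl]-4-methylnon-4-en-7-yn-1-yl acetate, via alkylzinc iodide 31 (not isolated)
Conditions: Zn dust (activated by TMSCl and 1,2-dibromoethane), LiCl, THF, 30 °C; then 6, PdCl2(dppf) (5 mol%), THF, 40 °C
Reagents that add atoms: none
Why: Negishi sp3–sp2 cross-coupling: zinc insertion into the primary iodide gives an alkylzinc that tolerates lactone, acetate, acetal and alkyne, and palladium-catalysed coupling with the Z vinyl iodide forms C8–C9 with retention of the Z geometry.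

Step 19
Reactants: 32 (1R,4Z)-1-[(2S,5S)-5-(2,2-dimethoxyethyl)-2-methyl-6-methylidene-7-oxooxepan-2-yl]-4-methylnon-4-en-7-yn-1-yl acetate
Product: 33 (1R,4Z)-4-methyl-1-[(2S,5S)-2-methyl-6-methylidene-7-oxo-5-(2-oxoethyl)oxepan-2-yl]non-4-en-7-yn-1-yl acetate
Conditions: LiBF4, MeCN–H2O (50:1), rt
Reagents that add atoms: water, O
Why: Mild Lewis acid hydrolysis of the dimethyl acetal releases the C3 aldehyde without affecting the acetate, the lactone or the skipped enyne.

Step 20
Reactants: 33 (1R,4Z)-4-methyl-1-[(2S,5S)-2-methyl-6-methylidene-7-oxo-5-(2-oxoethyl)oxepan-2-yl]non-4-en-7-yn-1-yl acetate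
Product: 35 target (1S,3S,4E,7Z,11R,12S)-11-acetoxy-3-hydroxycembra-4,7,15(17)-trien-16,12-olide, via macrocyclic triethylsilyl ether 34 (not isolated)
Conditions: Ni(cod)2 (15 mol%), L2·HBF4 [(4R,5R)-1,3-bis(2-isopropylphenyl)-4,5-diphenyl-4,5-dihydroimidazolium tetrafluoroborate, 15 mol%], KOt-Bu (15 mol%), Et3SiH (3 equiv), THF, 0.003 M, syringe-pump addition of 33, rt; concentrate; HF·pyridine, THF, 0 °C
Reagents that add atoms: none
Why: Proposed new method: a ligand-controlled nickel-catalysed reductive macrocyclisation of an ynal whose alkyne is a methyl-capped skipped (1,4-) enyne, run with a small C2-symmetric chiral N-heterocyclic carbene; zerovalent nickel binds aldehyde and alkyne and undergoes oxidative cyclisation to a five-membered oxanickelacycle, forming C3–C4 at the less hindered methyl-bearing alkyne carbon (endocyclic mode, favoured by small carbenes) on the aldehyde Re face selected by the chiral carbene (gives 3S); Si–H σ-bond metathesis and C–H reductive elimination then deliver H to C5 syn to the new C–C bond, which fixes 4E and closes the 14-membered ring, and fluoride removes the silyl group; the hindered 1,1-disubstituted enoate of the lactone is expected to be a much poorer partner than the aldehyde; the closest known reactions are the nickel/carbene/silane reductive macrocyclisation of ynals with achiral ligands and the intermolecular enantioselective aldehyde–alkyne reductive coupling with chiral carbenes.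

## Compound list

1 | but-2-yn-1-ol | CC#CCO | starting material
2 | sodium 2,2-bis(2-methoxyethoxy)-3-methyl-2,5-dihydro-1,2-oxaaluminol-2-uide (cyclic alkenylalanate, ring alkene cis) | [Na+].CC1=CCO[Al-]1(OCCOC)OCCOC | intermediate
3 | (Z)-3-iodobut-2-en-1-ol | I/C(C)=C\CO | intermediate
4 | (Z)-1-bromo-3-iodobut-2-ene | I/C(C)=C\CBr | intermediate
5 | prop-1-yn-1-ylmagnesium bromide | CC#C[Mg]Br | starting material
6 | (Z)-2-iodohept-2-en-5-yne | I/C(C)=C\CC#CC | intermediate
7 | but-3-yn-1-ol | C#CCCO | starting material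
8 | (but-3-yn-1-yloxy)(tert-butyl)dimethylsilane | C#CCCO[Si](C)(C)C(C)(C)C | intermediate
9 | oxirane | C1CO1 | starting material
10 | [(E)-4-{[tert-butyl(dimethyl)silyl]oxy}-2-methylbut-1-en-1-yl]dimethylaluminium | C[Al](C)/C=C(\C)CCO[Si](C)(C)C(C)(C)C | intermediate
11 | lithium butyl[(E)-4-{[tert-butyl(dimethyl)silyl]oxy}-2-methylbut-1-en-1-yl]dimethylaluminate | [Li+].CCCC[Al-](C)(C)/C=C(\C)CCO[Si](C)(C)C(C)(C)C | intermediate
12 | (E)-6-{[tert-butyl(dimethyl)silyl]oxy}-4-methylhex-3-en-1-ol | OCC/C=C(\C)CCO[Si](C)(C)C(C)(C)C | intermediate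
13 | tert-butyl{[(E)-6-chloro-3-methylhex-3-en-1-yl]oxy}dimethylsilane | ClCC/C=C(\C)CCO[Si](C)(C)C(C)(C)C | intermediate
14 | (E)-6-chloro-3-methylhex-3-en-1-ol | ClCC/C=C(\C)CCO | intermediate
15 | (E)-6-chloro-1-iodo-3-methylhex-3-ene | ClCC/C=C(\C)CCI | intermediate
16 | 3,3-dimethoxyprop-1-ene | C=CC(OC)OC | starting material
17 | 9-(3,3-dimethoxypropyl)-9-borabicyclo[3.3.1]nonane | COC(OC)CCB1C2CCCC1CCC2 | intermediate
18 | 3,3-dimethoxypropan-1-ol | OCCC(OC)OC | intermediate
19 | 3,3-dimethoxypropanal | O=CCC(OC)OC | intermediate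
20 | methyl prop-2-ynoate | C#CC(=O)OC | starting material
21 | [1-(methoxycarbonyl)ethenyl]bis(2-methylpropyl)aluminium | C=C(C(=O)OC)[Al](CC(C)C)CC(C)C | intermediate
22 | methyl 3-hydroxy-5,5-dimethoxy-2-methylidenepentanoate (racemic) | C=C(C(=O)OC)C(O)CC(OC)OC | intermediate
23 | methyl (Z)-2-(bromomethyl)-5,5-dimethoxypent-2-enoate | COC(=O)/C(CBr)=C/CC(OC)OC | intermediate
24 | bis[(E)-6-chloro-3-methylhex-3-en-1-yl]zinc | ClCC/C=C(\C)CC[Zn]CC/C(C)=C/CCCl | intermediate
25 | methyl (3S,6E)-9-chloro-3-(2,2-dimethoxyethyl)-6-methyl-2-methylidenenon-6-enoate | C=C(C(=O)OC)[C@H](CC(OC)OC)CC/C(C)=C/CCCl | intermediate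
26 | methyl (3S)-5-[(2R,3R)-3-(2-chloroethyl)-2-methyloxiran-2-yl]-3-(2,2-dimethoxyethyl)-2-methylidenepentanoate | C=C(C(=O)OC)[C@H](CC(OC)OC)CC[C@@]1(C)O[C@@H]1CCCl | intermediate
27 | (3S)-5-[(2R,3R)-3-(2-chloroethyl)-2-methyloxiran-2-yl]-3-(2,2-dimethoxyethyl)-2-methylidenepentanoic acid | C=C(C(=O)O)[C@H](CC(OC)OC)CC[C@@]1(C)O[C@@H]1CCCl | intermediate
28 | (4S,7S)-7-[(1R)-3-chloro-1-hydroxypropyl]-4-(2,2-dimethoxyethyl)-7-methyl-3-methylideneoxepan-2-one | C=C1C(=O)O[C@@](C)(CC[C@H]1CC(OC)OC)[C@@H](CCCl)O | intermediate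
29 | (1R)-3-chloro-1-[(2S,5S)-5-(2,2-dimethoxyethyl)-2-methyl-6-methylidene-7-oxooxepan-2-yl]propyl acetate | C=C1C(=O)O[C@@](C)(CC[C@H]1CC(OC)OC)[C@@H](CCCl)OC(C)=O | intermediate
30 | (1R)-1-[(2S,5S)-5-(2,2-dimethoxyethyl)-2-methyl-6-methylidene-7-oxooxepan-2-yl]-3-iodopropyl acetate | C=C1C(=O)O[C@@](C)(CC[C@H]1CC(OC)OC)[C@@H](CCI)OC(C)=O | intermediate
31 | {(3R)-3-acetoxy-3-[(2S,5S)-5-(2,2-dimethoxyethyl)-2-methyl-6-methylidene-7-oxooxepan-2-yl]propyl}zinc iodide | C=C1C(=O)O[C@@](C)(CC[C@H]1CC(OC)OC)[C@@H](CC[Zn]I)OC(C)=O | intermediate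
32 | (1R,4Z)-1-[(2S,5S)-5-(2,2-dimethoxyethyl)-2-methyl-6-methylidene-7-oxooxepan-2-yl]-4-methylnon-4-en-7-yn-1-yl acetate | C=C1C(=O)O[C@@](C)(CC[C@H]1CC(OC)OC)[C@@H](CC/C(C)=C\CC#CC)OC(C)=O | intermediate
33 | (1R,4Z)-4-methyl-1-[(2S,5S)-2-methyl-6-methylidene-7-oxo-5-(2-oxoethyl)oxepan-2-yl]non-4-en-7-yn-1-yl acetate | C=C1C(=O)O[C@@](C)(CC[C@H]1CC=O)[C@@H](CC/C(C)=C\CC#CC)OC(C)=O | intermediate
34 | 3-O-triethylsilyl ether of 35 | C=C1C(=O)O[C@@]2(C)CC[C@H]1C[C@H](O[Si](CC)(CC)CC)/C(C)=C/C/C=C(/C)CC[C@H]2OC(C)=O | intermediate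
35 | (1S,3S,4E,7Z,11R,12S)-11-acetoxy-3-hydroxycembra-4,7,15(17)-trien-16,12-olide (14-membered carbocycle fused to an α-methylene ε-lactone) | C=C1C(=O)O[C@@]2(C)CC[C@H]1C[C@H](O)/C(C)=C/C/C=C(/C)CC[C@H]2OC(C)=O | target

## Step count and risks

Total step count: 20. Longest linear sequence: 13 steps (steps 4–8, then 13–20, from but-3-yn-1-ol); the electrophile branch (steps 9–12) and the west fragment (steps 1–3) run in parallel.

The three steps most likely to fail:

**Step 20 (proposed new macrocyclisation).** Possible failures are exocyclic regiochemistry (C–C bond at C5), poor C3 selectivity, or nickel being tied up by the α-methylene lactone. The fallback uses known chemistry, sets out from 32 and comes back at 35. Hydrozirconation of the alkyne of 32 with Cp2Zr(H)Cl (THF, rt; zirconium settles on the methyl-bearing carbon) and iodinolysis give (1R,4Z,7E)-1-[(2S,5S)-5-(2,2-dimethoxyethyl)-2-methyl-6-methylidene-7-oxooxepan-2-yl]-8-iodo-4-methylnona-4,7-dien-1-yl acetate F1. Acetal hydrolysis (LiBF4, wet MeCN) gives the iodo aldehyde (1R,4Z,7E)-8-iodo-4-methyl-1-[(2S,5S)-2-methyl-6-methylidene-7-oxo-5-(2-oxoethyl)oxepan-2-yl]nona-4,7-dien-1-yl acetate F2. A Nozaki–Hiyama–Kishi macrocyclisation (CrCl2, catalytic NiCl2, DMSO–THF, high dilution, optionally with a Kishi-type chiral sulfonamide ligand) then closes C3–C4 with retention of the E geometry to give 35.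

**Step 13 (asymmetric SN2′ alkylation).** The enantioselectivity with an aliphatic Baylis–Hillman bromide and a functionalised dialkylzinc may be insufficient. The fallback sets out from 14 and 19 and comes back at 25. Alcohol 14 is converted (CBr4, PPh3) into (E)-1-bromo-6-chloro-3-methylhex-3-ene F3 and this (Mg, t-BuOMe) into [(E)-6-chloro-3-methylhex-3-en-1-yl]magnesium bromide F4. Aldehyde 19 is olefinated (Ph3P=CHCO2Me) to methyl (E)-5,5-dimethoxypent-2-enoate F5. Copper-catalysed asymmetric conjugate addition of F4 to F5 (CuBr·SMe2, Josiphos-type ferrocenyl diphosphine, t-BuOMe, −75 °C) sets C1. The magnesium enolate is trapped in the same flask with dimethylmethyleneiminium iodide to give methyl (3S,6E)-9-chloro-3-(2,2-dimethoxyethyl)-2-[(dimethylamino)methyl]-6-methylnon-6-enoate F6. Quaternisation with MeI gives the trimethylammonium iodide F7, and elimination with DBU gives 25.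

**Step 16 (7-exo epoxide opening at a tertiary carbon).** Elimination or rearrangement of the tertiary epoxide, or loss of the acetal, may compete with lactonisation of the free epoxy acid. The fallback sets out from 25 and comes back at 28, which is acetylated to 29 as in step 16. Ester 25 is saponified (LiOH) to (3S,6E)-9-chloro-3-(2,2-dimethoxyethyl)-6-methyl-2-methylidenenon-6-enoic acid F8 and re-esterified (Boc2O, DMAP, t-BuOH) to its tert-butyl ester F9. Shi epoxidation as in step 14 gives tert-butyl (3S)-5-[(2R,3R)-3-(2-chloroethyl)-2-methyloxiran-2-yl]-3-(2,2-dimethoxyethyl)-2-methylidenepentanoate F10. Here the lactone oxygen is delivered by the ester carbonyl: acid (CSA, or BF3·OEt2 at −78 °C, CH2Cl2) triggers attack on C12 with inversion through a dioxacarbenium ion that loses isobutene, giving 28 without a free epoxy acid ever being handled.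

Further compounds
F1 | step 20 | (1R,4Z,7E)-1-[(2S,5S)-5-(2,2-dimethoxyethyl)-2-methyl-6-methylidene-7-oxooxepan-2-yl]-8-iodo-4-methylnona-4,7-dien-1-yl acetate | C=C1C(=O)O[C@@](C)(CC[C@H]1CC(OC)OC)[C@@H](CC/C(C)=C\C/C=C(\C)I)OC(C)=O
F2 | step 20 | (1R,4Z,7E)-8-iodo-4-methyl-1-[(2S,5S)-2-methyl-6-methylidene-7-oxo-5-(2-oxoethyl)oxepan-2-yl]nona-4,7-dien-1-yl acetate | C=C1C(=O)O[C@@](C)(CC[C@H]1CC=O)[C@@H](CC/C(C)=C\C/C=C(\C)I)OC(C)=O
F3 | step 13 | (E)-1-bromo-6-chloro-3-methylhex-3-ene | ClCC/C=C(\C)CCBr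
F4 | step 13 | [(E)-6-chloro-3-methylhex-3-en-1-yl]magnesium bromide | ClCC/C=C(\C)CC[Mg]Br
F5 | step 13 | methyl (E)-5,5-dimethoxypent-2-enoate | COC(=O)/C=C/CC(OC)OC
F6 | step 13 | methyl (3S,6E)-9-chloro-3-(2,2-dimethoxyethyl)-2-[(dimethylamino)methyl]-6-methylnon-6-enoate (C2 epimers) | COC(=O)C(CN(C)C)[C@H](CC(OC)OC)CC/C(C)=C/CCCl
F7 | step 13 | [(3S,6E)-9-chloro-3-(2,2-dimethoxyethyl)-2-(methoxycarbonyl)-6-methylnon-6-en-1-yl]trimethylammonium iodide (C2 epimers) | COC(=O)C(C[N+](C)(C)C)[C@H](CC(OC)OC)CC/C(C)=C/CCCl.[I-]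
F8 | step 16 | (3S,6E)-9-chloro-3-(2,2-dimethoxyethyl)-6-methyl-2-methylidenenon-6-enoic acid | C=C(C(=O)O)[C@H](CC(OC)OC)CC/C(C)=C/CCCl
F9 | step 16 | tert-butyl (3S,6E)-9-chloro-3-(2,2-dimethoxyethyl)-6-methyl-2-methylidenenon-6-enoate | C=C(C(=O)OC(C)(C)C)[C@H](CC(OC)OC)CC/C(C)=C/CCCl
F10 | step 16 | tert-butyl (3S)-5-[(2R,3R)-3-(2-chloroethyl)-2-methyloxiran-2-yl]-3-(2,2-dimethoxyethyl)-2-methylidenepentanoate | C=C(C(=O)OC(C)(C)C)[C@H](CC(OC)OC)CC[C@@]1(C)O[C@@H]1CCCl
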